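In a one-step world, where free catalyst turns starting material straight into target, the loss is one comparison of two rates. These four flasks differ in how the charges go in:

the same everywhere: free catalyst 25 µM; time 15 min
- cedar: starting material 5.0 mM (fed, over 6.0 min); reagent 5.00 mM; all else is in the flask from the start; the feed brings no volume worth counting
- maple: starting material 5.0 mM; reagent 5.00 mM (in portions, 4, over 6.0 min); first portion at the start, last at 6.0 min
- elm: starting material 5.0 mM; reagent 5.00 mM (fed, over 6.0 min); all else is in the flask from the start; the feed brings no volume worth counting
- oak: starting material 5.0 mM; reagent 5.00 mM; everything together at the start

    starting material + free catalyst → catalyst intermediate A (k1 = 296 L mol⁻¹ s⁻¹)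
    reagent + catalyst intermediate A ⇌ catalyst intermediate B (K2 = 71 L mol⁻¹, k2 = 2490 L mol⁻¹ s⁻¹)
    catalyst intermediate B ⇌ catalyst intermediate C (K3 = 10, k3 = 7.05 s⁻¹)
    catalyst intermediate C ⇌ free catalyst + target (K4 = 0.27 M, k4 = 18.6 s⁻¹)
    2 starting material → self-condensation product (k5 = 1.18 L mol⁻¹ s⁻¹)

- percent here means starting material units held: one self-condensation product counts as two
- two of one species on the left: rate k times its square, two consumed each time
- run time (cedar): 15 min

* which flask leads in amount of self-condensation product, in percent of the starting material charged ("all alike" within 1.5 percentage points) (cedar / maple / elm / oak / all alike)
* how much self-condensation product is there at the end, in percent of the starting material charged: cedar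
* how much self-condensation product is there at the end, in percent of the starting material charged: maple
* how much self-condensation product is there at the end, in percent of the starting material charged: elm
* how much self-condensation product is there at the end, in percent of the starting material charged: oak

Capture runs at 296 L mol⁻¹ s⁻¹ times starting material times free catalyst, while self-condensation removes starting material at twice 1.18 L mol⁻¹ s⁻¹ times its square. Dividing one rate by the other removes time and leaves starting material over the even level, the concentration at which, with the catalyst wholly free, both paths take starting material equally fast: 3.14 mM.

But captured catalyst stands as catalyst intermediate A until reagent takes it up. Catalyst intermediate B falls back at 35.1 s⁻¹, faster than it moves on at 7.05 s⁻¹, so by these two rates 16.7 % of encounters pass. Counting this, and neglecting the return from catalyst intermediate C, gives a queue factor of 0.710. The split ratio, side loss over flow through the cycle, is then starting material over even level, times one plus queue factor times starting material over reagent.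

| Flask and moment | Starting material | Reagent | Split ratio | Share lost |
|---|---|---|---|---|
| oak, full charge | 5.0 mM | 5.00 mM | 2.73 | 73.2 % |
| oak, halfway | 2.50 mM | 5.00 mM | 1.08 | 51.9 % |
| maple or elm, full charge | 5.0 mM | 1.25 mM | 6.12 | 86.0 % |
| maple or elm, halfway | 2.50 mM | 1.25 mM | 1.93 | 65.9 % |
| cedar, during feed | 1.50 mM | 5.00 mM | 0.580 | 36.7 % |

The first two rows hold oak's reagent at its charge. In the formula the share tends to zero as starting material tends to zero, so we weight the first row once and the second 4 times, then divide by 6. By this estimate oak loses 46.8 % of its starting material.

For maple and elm we take reagent, as a rough stand-in, at a quarter of its charge. The ratio of these two flasks at full charge is then higher than oak's, and the same weighting gives an estimate of 58.2 %. With one reagent level for both, our reckoning gives maple and elm one figure.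

The last row is a trial level for cedar: the two paths together take 0.868 mM min⁻¹, close to the feed of 0.833 mM min⁻¹. So cedar should lose somewhat under the share in its row.

The forecast says 30 % for cedar, 60 % for maple, 62.5 % for elm and 49 % for oak, with elm leading. It holds that “starving the cycle of reagent by feeding or portioning it makes things worse than adding everything at once”, and it parts elm from maple where we do not.

The flasks give 31.5 % in cedar, 60.8 % in maple, 64.3 % in elm and 50.0 % in oak, so elm leads, as forecast. The neighbour of elm holds 20 mM of starting material, with the even level and queue factor unchanged and reagent again taken at a quarter of its charge. Its split ratio is 78.9 at full charge and 21.3 halfway, so the same weighting gives 80.1 %. That neighbour flask gave more, 88.9 %, with target at 11.0 % of its starting material.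

(The numbers belong to no real substance; the flask was simulated.)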